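**Plan**

- Numbering: ring C1 (side chain), C2 (OH), C3 (OMe), C4 (OH), C5, C6; chain C7–C8–C9(=O)–O–octadecyl.
- Cuts: C8–C9 and C9–O(octadecyl) in one operation, then C7–C8 (as C7=C8), then C1–C7. The oxygens on C2 and C4 travel as benzyl ethers.
- Enabling feature: C9 is a single carbonyl carbon between the C7–C8 unit on C1 and the octadecyl oxygen, so it corresponds to one CO placed between a C1 vinyl group and the fatty alcohol. The C2 oxygen could close a six-membered lactone onto C9, so it stays masked until the ester is in place.
- Forward order: the benzene ring, the only ring, is bought as symmetric 2-methoxyresorcinol. The sequence is benzylation, formylation at C1 (C1 and C5 are equivalent), methylenation, three-component carbonylation and hydrogenolysis.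
- Stereochemistry: the target has no stereocentre and no double-bond geometry. The only selectivity to control is linear versus branched carbonylation.

Key step: step 4

**Step 1**
Reactants: 1 2-methoxyresorcinol (2-methoxybenzene-1,3-diol); 2 benzyl bromide
Product: 3 1,3-bis(benzyloxy)-2-methoxybenzene
Conditions: BnBr (2.3 equiv), K2CO3 (3 equiv), acetone, reflux
Reagents that add atoms: benzyl bromide, BrCc1ccccc1
Why: A double Williamson ether synthesis should alkylate both phenoxides with the primary benzylic bromide, giving a symmetric diether whose masks tolerate the later acid catalysis, ylide and CO but leave under neutral hydrogenolysis.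

**Step 2**
Reactants: 3 1,3-bis(benzyloxy)-2-methoxybenzene; 4 N,N-dimethylformamide
Product: 7 2,4-bis(benzyloxy)-3-methoxybenzaldehyde, via chloroiminium salt 5 (not isolated), via aryl iminium salt 6 (not isolated)
Conditions: POCl3 (2 equiv), DMF, 0 °C; then 3, 75 °C; aq NaOAc, rt
Reagents that add atoms: N,N-dimethylformamide, CN(C)C=O; water, O
Why: In this Vilsmeier–Haack formylation, as with 1,2,3-trimethoxybenzene, attack should occur para to one benzyloxy group and ortho to the other rather than at C6, because the twisted central methoxy group donates poorly; the mirror symmetry of 3 makes the two reactive positions identical, and the iminium group blocks a second substitution.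

**Step 3**
Reactants: 7 2,4-bis(benzyloxy)-3-methoxybenzaldehyde; 8 methyltriphenylphosphonium bromide
Product: 10 1,3-bis(benzyloxy)-4-ethenyl-2-methoxybenzene, via methylenetriphenylphosphorane 9 (not isolated)
Conditions: Ph3PCH3Br (1.5 equiv), KOtBu (1.4 equiv), THF, 0 °C; then 7, 0 °C to rt
Reagents that add atoms: methyltriphenylphosphonium bromide, C[P+](c1ccccc1)(c1ccccc1)c1ccccc1.[Br-]
Why: Wittig methylenation with the non-stabilised ylide should convert the non-enolisable aryl aldehyde into the terminal styrene, driven by formation of the P=O bond, while the benzyl and methyl ethers are inert to the ylide.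

**Step 4**
Reactants: 10 1,3-bis(benzyloxy)-4-ethenyl-2-methoxybenzene; 11 carbon monoxide; 12 octadecan-1-ol
Product: 13 octadecyl 3-[2,4-bis(benzyloxy)-3-methoxyphenyl]propanoate
Conditions: CO (30 bar), 12 (1.5 equiv), Pd(OAc)2 (1 mol%), 1,2-bis(di-tert-butylphosphinomethyl)benzene (5 mol%), MeSO3H (10 mol%), toluene, 80 °C
Reagents that add atoms: carbon monoxide, [C-]#[O+]; octadecan-1-ol, CCCCCCCCCCCCCCCCCCO
Why: Pd(OAc)2, the diphosphine, the sulfonic acid and the alcohol should generate a cationic hydride of divalent palladium that adds reversibly to C7=C8 of 10; CO then inserts into the primary alkyl bound through C8 (new C8–C9 bond), and octadecan-1-ol cleaves the acyl (new C9–O bond) and returns the hydride. This is the hydride-cycle alkoxycarbonylation (hydroesterification) of vinylarenes, for which bulky chelating di-tert-butylphosphines are the established way to the linear 3-arylpropanoate. No ring is closed, no stereocentre is created and every atom of the three components ends up in 13, so the only selectivity needed is linear over branched. That selectivity rests on the four tert-butyl groups of the chelate, which crowd out the secondary benzylic alkyl at C7, and on the C2 benzyloxy group of 10, which adds ortho strain to that isomer and hinders its eta-3 benzyl stabilisation. Because both phenols are benzyl ethers, no internal oxygen nucleophile can intercept the acyl at C9, so the six-membered lactone cannot form and a free acid stage is never passed. The acid is held to a few equivalents per palladium and is largely buffered by the excess phosphine, which should spare the electron-rich styrene from cationic oligomerisation.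

**Step 5**
Reactants: 13 octadecyl 3-[2,4-bis(benzyloxy)-3-methoxyphenyl]propanoate
Product: 14 octadecyl 3-(2,4-dihydroxy-3-methoxyphenyl)propanoate
Conditions: H2 (1 atm), 10% Pd/C, EtOAc, rt; filtration through Celite, evaporation below 30 °C
Reagents that add atoms: none
Why: Catalytic hydrogenolysis of the two aryl benzyl ethers runs at neutral pH and room temperature, where the alkyl ester, the aryl methyl ether and the arene should be untouched and the freed C2 phenol has no acid or base to catalyse acyl transfer from C9.

**Compound list**

1 | 2-methoxyresorcinol (2-methoxybenzene-1,3-diol) | COc1c(O)cccc1O | starting material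
2 | benzyl bromide | BrCc1ccccc1 | starting material
3 | 1,3-bis(benzyloxy)-2-methoxybenzene | COc1c(OCc2ccccc2)cccc1OCc1ccccc1 | intermediate
4 | N,N-dimethylformamide | CN(C)C=O | starting material
5 | (chloromethylidene)dimethyliminium dichlorophosphate (chloroiminium salt) | C[N+](C)=CCl.[O-]P(=O)(Cl)Cl | intermediate
6 | [2,4-bis(benzyloxy)-3-methoxyphenyl]methylidene(dimethyl)iminium dichlorophosphate (aryl iminium salt) | C[N+](C)=Cc1ccc(OCc2ccccc2)c(OC)c1OCc1ccccc1.[O-]P(=O)(Cl)Cl | intermediate
7 | 2,4-bis(benzyloxy)-3-methoxybenzaldehyde | O=Cc1ccc(OCc2ccccc2)c(OC)c1OCc1ccccc1 | intermediate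
8 | methyltriphenylphosphonium bromide | C[P+](c1ccccc1)(c1ccccc1)c1ccccc1.[Br-] | starting material
9 | methylenetriphenylphosphorane | C=P(c1ccccc1)(c1ccccc1)c1ccccc1 | intermediate
10 | 1,3-bis(benzyloxy)-4-ethenyl-2-methoxybenzene | C=Cc1ccc(OCc2ccccc2)c(OC)c1OCc1ccccc1 | intermediate
11 | carbon monoxide | [C-]#[O+] | starting material
12 | octadecan-1-ol | CCCCCCCCCCCCCCCCCCO | starting material
13 | octadecyl 3-[2,4-bis(benzyloxy)-3-methoxyphenyl]propanoate | CCCCCCCCCCCCCCCCCCOC(=O)CCc1ccc(OCc2ccccc2)c(OC)c1OCc1ccccc1 | intermediate
14 | octadecyl 3-(2,4-dihydroxy-3-methoxyphenyl)propanoate | CCCCCCCCCCCCCCCCCCOC(=O)CCc1ccc(O)c(OC)c1O | target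

Total step count: 5
Longest linear sequence: 5 (1 → 3 → 7 → 10 → 13 → 14)

**Steps most likely to fail**

1. Step 4.
   - Risks: the linear preference may erode through carbonylation of the benzylic palladium alkyl. The electron-rich styrene may be lost to acid-induced cationic oligomerisation or to Markovnikov addition of the alcohol. Alcoholysis of the acyl may be slow with only a small excess of a waxy alcohol.
   - Fallback: it sets out from styrene 10. Olefin cross-metathesis with commercial octadecyl acrylate (CCCCCCCCCCCCCCCCCCOC(=O)C=C), using the second-generation Hoveyda–Grubbs catalyst in CH2Cl2 at 40 °C, should give octadecyl (E)-3-[2,4-bis(benzyloxy)-3-methoxyphenyl]prop-2-enoate F1. Treatment with H2 and 10% Pd/C in EtOAc should then saturate C7=C8 and cleave both benzyl ethers in one operation, returning to the route at target 14.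

2. Step 5.
   - Risks: the crowded C2 benzyl ether may cleave slowly, prolonging contact with the catalyst support. The freed C2 phenol may then close onto C9 with expulsion of the fatty alcohol during concentration or chromatography.
   - Fallback: it sets out from 13 and replaces the surface reaction with a Lewis-acid ionisation. BCl3 (excess) with pentamethylbenzene as a non-basic benzyl-cation scavenger in CH2Cl2 at −78 °C should give octadecyl 3-{2,4-bis[(dichloroboranyl)oxy]-3-methoxyphenyl}propanoate F2. In F2 both phenol oxygens are held on boron and cannot attack C9, and the low temperature should spare the C3 methyl ether. A cold quench into sodium phosphate buffer at pH 7 releases the phenols and returns to the route at target 14.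

3. Step 2.
   - Risks: substitution of the crowded trialkoxyarene may be sluggish. The benzyl group next to the iminium may be lost to the hydrogen chloride formed at the temperature required.
   - Fallback: it sets out from 3. Electrophilic bromination with NBS in MeCN at 0 °C in the dark should follow the same para-to-benzyloxy regiochemistry and give 1,3-bis(benzyloxy)-4-bromo-2-methoxybenzene F3. Suzuki–Miyaura vinylation with potassium vinyltrifluoroborate (CH2=CHBF3K), PdCl2(dppf) and Cs2CO3 in THF/H2O at 80 °C then returns to the route at styrene 10, which makes the aldehyde and the Wittig step unnecessary.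

**Further compounds**

F1 | step 4 | octadecyl (E)-3-[2,4-bis(benzyloxy)-3-methoxyphenyl]prop-2-enoate | CCCCCCCCCCCCCCCCCCOC(=O)/C=C/c1ccc(OCc2ccccc2)c(OC)c1OCc1ccccc1
F2 | step 5 | octadecyl 3-{2,4-bis[(dichloroboranyl)oxy]-3-methoxyphenyl}propanoate | CCCCCCCCCCCCCCCCCCOC(=O)CCc1ccc(OB(Cl)Cl)c(OC)c1OB(Cl)Cl
F3 | step 2 | 1,3-bis(benzyloxy)-4-bromo-2-methoxybenzene | COc1c(OCc2ccccc2)ccc(Br)c1OCc1ccccc1
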